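**Plan**

1. Ring A (the central ring: C1 OMe, C2 CH2Ar', C3 OH, C5 CH2CH2Ar) is a 5-alkylresorcinol whose 1,3-oxygens are the alternate carbonyls of a tetraketide, with C4 the former carboxyl-bearing carbon. This is what allows an aldol aromatisation.
2. Retrosynthesis: restore a benzyl ester at C4, cut ring A C4–C5 (aldol), then C5–C6 (dianion Claisen), C2–CH2Ar' (enolate benzylation) and C1–C2 (acetylation of the dioxinone methyl).
3. Forward: the chain is joined on 2,2,6-trimethyl-dioxinone in the order C1–C2, C2–CH2Ar', C5–C6. Thermolysis with benzyl alcohol and aldol closure then make ring A, the only ring formed; both outer rings are bought.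
4. End game: methylation of the non-chelated C1 hydroxyl, hydrogenolysis of three benzyl groups, thermal loss of the C4 carboxyl.
5. Stereochemistry: the target has no stereogenic element. Stereocentres that appear transiently in the branched chain intermediates are carried as racemates and vanish on aromatisation.

Key step: step 6

Assumption: the target SMILES has no stereodescriptor and the molecule is achiral, so "single enantiomer" means the one achiral compound and no enantiocontrol is needed.

**Route**

Step 1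
Reactants: 1 dihydrocoumarin (chroman-2-one)
Product: 2 3-(2-hydroxyphenyl)-N-methoxy-N-methylpropanamide
Conditions: MeNH(OMe)·HCl, i-PrMgCl, THF, −20 → 0 °C; aq. NH4Cl
Reagents that add atoms: N,O-dimethylhydroxylamine hydrochloride, CNOC.Cl
Why: Weinreb aminolysis of a lactone, in which the chloromagnesium amide opens the activated aryl ester and the phenoxide leaving group makes the opening easy and irreversible.

Step 2
Reactants: 2 3-(2-hydroxyphenyl)-N-methoxy-N-methylpropanamide
Product: 3 3-[2-(benzyloxy)phenyl]-N-methoxy-N-methylpropanamide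
Conditions: BnBr, K2CO3, DMF, rt
Reagents that add atoms: benzyl bromide, BrCc1ccccc1
Why: Williamson ether synthesis on the phenoxide; the Weinreb amide is inert to carbonate and the benzyl ether later falls in the same hydrogenolysis as the other benzyl groups.

Step 3
Reactants: 4 2,2,6-trimethyl-4H-1,3-dioxin-4-one
Product: 5 2,2-dimethyl-6-(2-oxopropyl)-4H-1,3-dioxin-4-one
Conditions: LiHMDS, THF, −78 °C; then AcCl, −78 → −20 °C (enolate in excess)
Reagents that add atoms: acetyl chloride, CC(Cl)=O
Why: Claisen-type γ-acylation of the lithium dienolate of the dioxinone at its exocyclic carbon, run with excess enolate because the keto-dioxinone formed is more acidic than 4.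

Step 4
Reactants: 5 2,2-dimethyl-6-(2-oxopropyl)-4H-1,3-dioxin-4-one; 6 4-(benzyloxy)benzyl bromide (commercial; also available from the alcohol with PBr3)
Product: 7 6-{1-[4-(benzyloxy)phenyl]-3-oxobutan-2-yl}-2,2-dimethyl-4H-1,3-dioxin-4-one (racemic)
Conditions: K2CO3, MeCN, rt (6 slightly substoichiometric)
Reagents that add atoms: none
Why: Enolate C-alkylation (SN2) of the doubly activated methylene between the ketone and dioxinone C6 with a reactive benzylic bromide puts the future ring A C2 substituent in place before the ring exists, so its position between the two oxygens is fixed by connectivity; the new stereocentre is racemic and is erased on aromatisation.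

Step 5
Reactants: 7 6-{1-[4-(benzyloxy)phenyl]-3-oxobutan-2-yl}-2,2-dimethyl-4H-1,3-dioxin-4-one; 3 3-[2-(benzyloxy)phenyl]-N-methoxy-N-methylpropanamide
Product: 8 6-{1-[4-(benzyloxy)phenyl]-7-[2-(benzyloxy)phenyl]-3,5-dioxoheptan-2-yl}-2,2-dimethyl-4H-1,3-dioxin-4-one (racemic, keto–enol mixture)
Conditions: LDA (2.1 equiv), THF, −78 → −40 °C; then 3, −78 → −20 °C; aq. NH4Cl
Reagents that add atoms: none
Why: Dianion Claisen acylation of a β-dicarbonyl-type compound: LDA removes the methine proton and then a methyl proton, and the more reactive terminal carbanion attacks the Weinreb amide, whose chelated tetrahedral intermediate prevents over-addition and proton transfer to unreacted dianion.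

Step 6
Reactants: 8 6-{1-[4-(benzyloxy)phenyl]-7-[2-(benzyloxy)phenyl]-3,5-dioxoheptan-2-yl}-2,2-dimethyl-4H-1,3-dioxin-4-one; 9 benzyl alcohol
Product: 13 benzyl 3-[4-(benzyloxy)benzyl]-6-{2-[2-(benzyloxy)phenyl]ethyl}-2,4-dihydroxybenzoate, via the acylketene 4-[4-(benzyloxy)benzyl]-9-[2-(benzyloxy)phenyl]non-1-ene-1,3,5,7-tetrone 10 (not isolated), via benzyl 4-[4-(benzyloxy)benzyl]-9-[2-(benzyloxy)phenyl]-3,5,7-trioxononanoate 11 (not isolated), via benzyl 3-[4-(benzyloxy)benzyl]-6-{2-[2-(benzyloxy)phenyl]ethyl}-6-hydroxy-2,4-dioxocyclohexane-1-carboxylate 12 (not isolated)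
Conditions: 9 (2 equiv), PhMe, 110 °C; cool, Cs2CO3, i-PrOH/CH2Cl2, rt; then HCl (i-PrOH), rt
Reagents that add atoms: none
Why: Heating 8 triggers retro-hetero-Diels–Alder loss of acetone to acylketene 10, which the excess benzyl alcohol captures to give triketo ester 11. Under caesium carbonate the doubly activated C2 methylene of 11 (between the ester and the C3 ketone) adds to the chain-terminal C7 ketone in a 6-(enolexo)-exo-trig aldol to carbinol 12, and acid-promoted dehydration with enolisation of the two remaining ketones aromatises ring A, its C4–C5 bond being the one formed. This is the known biomimetic aromatisation of 3,5,7-triketo esters generated from diketo-dioxinones by ketene trapping, which gives β-resorcylate esters. No stereocentre is created, and the transient stereocentres of 8, 11 and 12 disappear on aromatisation. The step needs aldol closure to prevail over Claisen closure (C6 onto the ester, to an acylphloroglucinol) and over capture of the ketene by an internal enol (pyrone); the weakly electrophilic benzyl ester, the mild carbonate base and the excess of alcohol during thermolysis should secure this, and the benzyl group on chain C4 still leaves the one hydrogen needed for enolisation.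

Step 7
Reactants: 13 benzyl 3-[4-(benzyloxy)benzyl]-6-{2-[2-(benzyloxy)phenyl]ethyl}-2,4-dihydroxybenzoate
Product: 14 benzyl 3-[4-(benzyloxy)benzyl]-6-{2-[2-(benzyloxy)phenyl]ethyl}-2-hydroxy-4-methoxybenzoate
Conditions: MeI (1.2 equiv), K2CO3, acetone, rt
Reagents that add atoms: methyl iodide, CI
Why: Williamson methylation that is chemoselective for the 4-hydroxyl (ring A C1), because the 2-hydroxyl is hydrogen-bonded to the ester carbonyl, less acidic and more hindered.

Step 8
Reactants: 14 benzyl 3-[4-(benzyloxy)benzyl]-6-{2-[2-(benzyloxy)phenyl]ethyl}-2-hydroxy-4-methoxybenzoate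
Product: 15 2-hydroxy-3-(4-hydroxybenzyl)-6-[2-(2-hydroxyphenyl)ethyl]-4-methoxybenzoic acid
Conditions: H2 (1 atm), 10% Pd/C, EtOAc/MeOH, rt
Reagents that add atoms: none
Why: Catalytic hydrogenolysis cleaves the benzyl ester and both aryl benzyl ethers in one operation, while the diarylmethane and bibenzyl C–C bonds and the methyl ether are inert.

Step 9
Reactants: 15 2-hydroxy-3-(4-hydroxybenzyl)-6-[2-(2-hydroxyphenyl)ethyl]-4-methoxybenzoic acid
Product: 16 2-(4-hydroxybenzyl)-5-[2-(2-hydroxyphenyl)ethyl]-3-methoxyphenol (target)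
Conditions: DMF, 130 °C, Ar
Reagents that add atoms: none
Why: Thermal protodecarboxylation of a salicylic-type acid through its ipso-protonated keto tautomer, favoured by the ortho hydroxyl and para methoxyl; acids with this 2-hydroxy-4-alkoxy-3,6-dialkyl pattern (the cannabinoid acids) are known to lose CO2 on mild heating.

**Compound list**

1 | dihydrocoumarin (chroman-2-one) | O=C1CCc2ccccc2O1 | starting material
2 | 3-(2-hydroxyphenyl)-N-methoxy-N-methylpropanamide | CON(C)C(=O)CCc1ccccc1O | intermediate
3 | 3-[2-(benzyloxy)phenyl]-N-methoxy-N-methylpropanamide | CON(C)C(=O)CCc1ccccc1OCc1ccccc1 | intermediate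
4 | 2,2,6-trimethyl-4H-1,3-dioxin-4-one | CC1=CC(=O)OC(C)(C)O1 | starting material
5 | 2,2-dimethyl-6-(2-oxopropyl)-4H-1,3-dioxin-4-one | CC(=O)CC1=CC(=O)OC(C)(C)O1 | intermediate
6 | 4-(benzyloxy)benzyl bromide | BrCc1ccc(OCc2ccccc2)cc1 | starting material
7 | 6-{1-[4-(benzyloxy)phenyl]-3-oxobutan-2-yl}-2,2-dimethyl-4H-1,3-dioxin-4-one (racemic) | CC(=O)C(Cc1ccc(OCc2ccccc2)cc1)C1=CC(=O)OC(C)(C)O1 | intermediate
8 | 6-{1-[4-(benzyloxy)phenyl]-7-[2-(benzyloxy)phenyl]-3,5-dioxoheptan-2-yl}-2,2-dimethyl-4H-1,3-dioxin-4-one (racemic) | CC1(C)OC(=O)C=C(C(Cc2ccc(OCc3ccccc3)cc2)C(=O)CC(=O)CCc2ccccc2OCc2ccccc2)O1 | intermediate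
9 | benzyl alcohol | OCc1ccccc1 | starting material
10 | 4-[4-(benzyloxy)benzyl]-9-[2-(benzyloxy)phenyl]non-1-ene-1,3,5,7-tetrone (acylketene; not isolated) | O=C=CC(=O)C(Cc1ccc(OCc2ccccc2)cc1)C(=O)CC(=O)CCc1ccccc1OCc1ccccc1 | intermediate
11 | benzyl 4-[4-(benzyloxy)benzyl]-9-[2-(benzyloxy)phenyl]-3,5,7-trioxononanoate (not isolated) | O=C(OCc1ccccc1)CC(=O)C(Cc1ccc(OCc2ccccc2)cc1)C(=O)CC(=O)CCc1ccccc1OCc1ccccc1 | intermediate
12 | benzyl 3-[4-(benzyloxy)benzyl]-6-{2-[2-(benzyloxy)phenyl]ethyl}-6-hydroxy-2,4-dioxocyclohexane-1-carboxylate (stereoisomer and tautomer mixture; not isolated) | O=C(OCc1ccccc1)C1C(=O)C(Cc2ccc(OCc3ccccc3)cc2)C(=O)CC1(O)CCc1ccccc1OCc1ccccc1 | intermediate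
13 | benzyl 3-[4-(benzyloxy)benzyl]-6-{2-[2-(benzyloxy)phenyl]ethyl}-2,4-dihydroxybenzoate | O=C(OCc1ccccc1)c1c(O)c(Cc2ccc(OCc3ccccc3)cc2)c(O)cc1CCc1ccccc1OCc1ccccc1 | intermediate
14 | benzyl 3-[4-(benzyloxy)benzyl]-6-{2-[2-(benzyloxy)phenyl]ethyl}-2-hydroxy-4-methoxybenzoate | O=C(OCc1ccccc1)c1c(O)c(Cc2ccc(OCc3ccccc3)cc2)c(OC)cc1CCc1ccccc1OCc1ccccc1 | intermediate
15 | 2-hydroxy-3-(4-hydroxybenzyl)-6-[2-(2-hydroxyphenyl)ethyl]-4-methoxybenzoic acid | O=C(O)c1c(O)c(Cc2ccc(O)cc2)c(OC)cc1CCc1ccccc1O | intermediate
16 | 2-(4-hydroxybenzyl)-5-[2-(2-hydroxyphenyl)ethyl]-3-methoxyphenol | COc1cc(CCc2ccccc2O)cc(O)c1Cc1ccc(O)cc1 | target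

**Step count**

Total steps: 9. Longest linear sequence: 7 steps (from 4 through steps 3, 4, 5, 6, 7, 8, 9; the branch from 1 through steps 1, 2, 5–9 is equally long).

**Steps most likely to fail, with fallbacks**

Step 5. The second deprotonation of the branched, fully substituted enolate of 7 may be incomplete, or the dianion may be too hindered to acylate cleanly, so conversion could be poor and self-condensation could compete. The fallback sets out from 5 and comes back at 13, moving the benzylation to after the ring closure. The dianion of unbranched 5 (LDA, THF, −78 °C) is acylated with 3 to give 6-{6-[2-(benzyloxy)phenyl]-2,4-dioxohexyl}-2,2-dimethyl-4H-1,3-dioxin-4-one F1. Thermolysis with 9 in toluene at 110 °C gives, through the acylketene 9-[2-(benzyloxy)phenyl]non-1-ene-1,3,5,7-tetrone F2, the triketo ester benzyl 9-[2-(benzyloxy)phenyl]-3,5,7-trioxononanoate F3. Cs2CO3 and then HCl take this through the aldol adduct benzyl 2-{2-[2-(benzyloxy)phenyl]ethyl}-2-hydroxy-4,6-dioxocyclohexane-1-carboxylate F4 to benzyl 2-{2-[2-(benzyloxy)phenyl]ethyl}-4,6-dihydroxybenzoate F5. Friedel–Crafts benzylation of F5 with 4-(benzyloxy)benzyl alcohol (OCc1ccc(OCc2ccccc2)cc1; BF3·OEt2, CH2Cl2, −20 → 0 °C) should then go between the two hydroxyls, because the other free position is para to the chelated, less donating hydroxyl and flanked by the side chain, as in ester-blocked alkylation of 6-alkylresorcylates; this gives 13. The weakness of this alternative is possible competing attack on the pendant aryl ether ring, which is why it is not the main route.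

Step 4. The ambident enolate of 5 may be alkylated on oxygen or twice on carbon, eroding the supply of mono-C-benzylated material. The fallback sets out from 4 and comes back at 7, inverting the order of the two C–C bond formations at the dioxinone methyl. The lithium dienolate of 4 (LDA, THF/DMPU, −78 °C) is γ-alkylated with 6 to give 6-{2-[4-(benzyloxy)phenyl]ethyl}-2,2-dimethyl-4H-1,3-dioxin-4-one F6. Its γ-lithio derivative (LiHMDS, THF, −78 °C, enolate in excess) is then acetylated with acetyl chloride to give 7; here only one alkylatable position exists at the benzylation stage.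

Step 6. The acylketene may be captured by an internal enol (pyrone formation) before benzyl alcohol reaches it, the Claisen mode may compete, or the hindered aldol adduct may dehydrate slowly. The fallback sets out from 8 and comes back at 14, closing the same ring A C4–C5 bond without generating a ketene. Treating 8 with Cs2CO3 and then acid at rt uses dioxinone C5 itself as the aldol donor and gives the acetonide-masked resorcylate 8-[4-(benzyloxy)benzyl]-5-{2-[2-(benzyloxy)phenyl]ethyl}-7-hydroxy-2,2-dimethyl-4H-1,3-benzodioxin-4-one F7, in which only the correct hydroxyl is free. MeI/K2CO3 in acetone gives 8-[4-(benzyloxy)benzyl]-5-{2-[2-(benzyloxy)phenyl]ethyl}-7-methoxy-2,2-dimethyl-4H-1,3-benzodioxin-4-one F8. Sodium benzyloxide (9, NaH, THF, 0 °C → rt) then opens the benzodioxinone with loss of acetone to give 14.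

**Further compounds**

F1 | step 5 | 6-{6-[2-(benzyloxy)phenyl]-2,4-dioxohexyl}-2,2-dimethyl-4H-1,3-dioxin-4-one | CC1(C)OC(=O)C=C(CC(=O)CC(=O)CCc2ccccc2OCc2ccccc2)O1
F2 | step 5 | 9-[2-(benzyloxy)phenyl]non-1-ene-1,3,5,7-tetrone | O=C=CC(=O)CC(=O)CC(=O)CCc1ccccc1OCc1ccccc1
F3 | step 5 | benzyl 9-[2-(benzyloxy)phenyl]-3,5,7-trioxononanoate | O=C(OCc1ccccc1)CC(=O)CC(=O)CC(=O)CCc1ccccc1OCc1ccccc1
F4 | step 5 | benzyl 2-{2-[2-(benzyloxy)phenyl]ethyl}-2-hydroxy-4,6-dioxocyclohexane-1-carboxylate | O=C(OCc1ccccc1)C1C(=O)CC(=O)CC1(O)CCc1ccccc1OCc1ccccc1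
F5 | step 5 | benzyl 2-{2-[2-(benzyloxy)phenyl]ethyl}-4,6-dihydroxybenzoate | O=C(OCc1ccccc1)c1c(O)cc(O)cc1CCc1ccccc1OCc1ccccc1
F6 | step 4 | 6-{2-[4-(benzyloxy)phenyl]ethyl}-2,2-dimethyl-4H-1,3-dioxin-4-one | CC1(C)OC(=O)C=C(CCc2ccc(OCc3ccccc3)cc2)O1
F7 | step 6 | 8-[4-(benzyloxy)benzyl]-5-{2-[2-(benzyloxy)phenyl]ethyl}-7-hydroxy-2,2-dimethyl-4H-1,3-benzodioxin-4-one | CC1(C)OC(=O)c2c(CCc3ccccc3OCc3ccccc3)cc(O)c(Cc3ccc(OCc4ccccc4)cc3)c2O1
F8 | step 6 | 8-[4-(benzyloxy)benzyl]-5-{2-[2-(benzyloxy)phenyl]ethyl}-7-methoxy-2,2-dimethyl-4H-1,3-benzodioxin-4-one | CC1(C)OC(=O)c2c(CCc3ccccc3OCc3ccccc3)cc(OC)c(Cc3ccc(OCc4ccccc4)cc3)c2O1
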